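Atom labels follow elemanolide numbering: C1=C2 vinyl, C3=C4(–C15) propenyl arm, ring C5–C10, lactone C11/C12/C13, methyl C14.

## The problem

The target is a cyclohexane (C5–C10) with a trans-fused α-methylene-γ-butyrolactone across C6–C7, an acyloxy group at C8, a 3-hydroxyprop-1-en-2-yl arm at C5 and a quaternary C10 bearing methyl and vinyl. The four contiguous ring centres C5–C8 are all-trans and can all be equatorial. At C10 the vinyl group is cis to the C5 arm and therefore axial in that chair, the reverse of the usual elemane pattern, so the C5/C10 dyad has to be built deliberately. C5 and C10 are best set together and can then steer C6 and C7 through a chair. C8 is 1,3 to the quaternary centre and cannot be controlled from it, so it is taken from the chiral pool, as is the (S)-centre of the ester side chain. The α-methylene lactone is a Michael acceptor, and the β-hydroxy ester is prone to elimination, acyl migration and epimerisation. The three different C=C bonds rule out late hydrogenation, ozonolysis or hydroboration, and the cis-1,2-dialkenylcyclohexane can undergo Cope rearrangement on strong heating. Any C6 aldehyde intermediate is β,γ-unsaturated and epimerisable at C5. The enabling feature is that C7 is the γ-carbon of a 2-(alkoxycarbonyl)allyl unit (C13–C11(–C12)=C7) while C6 is a carbinol carbon: making the single bond C6–C7 by allyl addition to a C6 aldehyde closes the cyclohexane and leaves the C6 alkoxide beside the C12 ester, ready to close the lactone with the exocyclic methylene already present.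

## Retrosynthesis

**Ester and silyl groups (31 ⇒ 30 ⇒ 26 + 29).** The C8–O acyl bond is cut last. The β-oxygenated ester would not survive hydride reagents or base, and a silyl ether on O8 is needed earlier to stop the lactone from closing towards C8. Alcohol 26 has a single free hydroxyl, so the forward acylation with acid 29 needs no selectivity, and one fluoride step then frees both primary alcohols.

**Key disconnection (25 ⇒ 22).** Cutting C6–C7 and O–C12 of lactone 25 opens both rings at once and leads to the acyclic aldehyde 22, which has only three stereocentres (C5, C8, C10). The neighbouring cuts (C7–C8 or C5–C6) would each leave the lactone and the methylene to be added afterwards. The forward step must give the anti (trans) relationship at C6/C7 relative to C5 and C8.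

**Allyl bromide and aldehyde (22 ⇒ 21 ⇒ 20 ⇒ 19 ⇒ 17 + 18).** The C7–C11 bond is cut by a Morita–Baylis–Hillman disconnection to the α-silyloxy aldehyde 17 and methyl acrylate 18. The C13 bromide comes from the adduct 19 by allylic transposition. The C6 aldehyde is unveiled only at the end, from a 4-methoxybenzyl ether, because it is the most fragile function and because an amine-free oxidation is needed beside the bromomethyl acrylate.

**Oxidation-state changes (17 ⇒ 16 ⇒ 15 ⇒ 14).** The C7 aldehyde of 17 is drawn from a primary triethylsilyl ether that can be oxidised directly beside a secondary one. The C6 ether of 16 goes back through alcohol 15 to carboxylic acid 14. This costs three steps but uses only reactions that ignore the three alkenes.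

**C5–C10 bond (14 ⇒ 12 ⇒ 7 + 11).** The vicinal tertiary/quaternary dyad is cut by an ester-enolate Claisen transform to the allylic ester 12. A chair transition state relates alkene and enolate geometry to the relative configuration, and a chiral boron reagent supplies the absolute sense. An alkylation or conjugate-addition cut would have to form the quaternary centre against a branched neighbour without such a relay. The target needs vinyl cis to the C5 arm, which requires the (Z)-allylic alcohol 7 together with the ketene acetal that has the 2-propenyl group cis to the allyloxy oxygen. The partner is acid 11.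

**Fragments (7 ⇒ 6 ⇒ 5 ⇒ 3 ⇒ 2 ⇒ 1; 11 ⇒ 10 ⇒ 9 ⇒ 8; 29 ⇒ 28 ⇒ 27).**
- Alcohol 7 is cut at C10–CH3 (syn carbocupration of ynoate 5) and at the alkyne/ester bond, back to the bis-silyl ether 3 of pentynediol 2. Diol 2 is glycidol 1 plus acetylide, so C8 is bought.
- Acid 11 is the reduced, silylated form of commercial monomethyl itaconate 8.
- Acid 29 is the silylated, saponified hydroxy ester 27.

## Roads not taken

**Alternative 1:** Cut C5–C10 and C8–C9 by an intramolecular Diels–Alder reaction. The triene ester A1, a 2-silyloxydiene tethered through C15–O to a methacrylate, would cyclise to the cis-fused bicyclic lactone A2.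
- Merits: the quaternary centre and C5 form in one step. The six-membered tether lactone forces the C1 carbonyl and C4 to be cis, which is the relationship this target has. Reduction to the lactol and methylenation would reveal the vinyl group and free O15 together. No stoichiometric chiral reagent would be needed if a chiral Lewis acid worked.
- Weak points: A1 is an electron-rich cross-conjugated triene prone to dimerise. Ester tethers resist the reactive conformation and usually need strong heating. A1 has no stereocentre, so absolute control rests on a catalyst with little precedent for this tether. After A2, C6, C7 and C8 must still be set one by one, including oxygenation of the unactivated C8 and attachment of the acrylate unit.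
- Comparison: this road is shorter to the carbocycle and better in reagent economy. The chosen plan sets C8 from the chiral pool and makes C6, C7, both rings and the methylene in one step.

**Alternative 2:** Cut C7–C8 by an intramolecular Stetter reaction. A carbene catalyst would turn the C8 aldehyde of the aldehyde–enoate A3 into an acyl anion equivalent that adds to C7, giving cyclohexanone A4.
- Merits: the step is catalytic. The C8 ketone makes C7 epimerisable, so the trans arrangement can be reached under thermodynamic control, which the kinetically controlled chromium step cannot offer. Reduction of the ketone from the axial side would give the equatorial C8 alcohol.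
- Weak points: A3 already needs three contiguous centres (C5, C6, C10), so C6 must be set acyclically. The neopentyl aldehyde beside the quaternary centre is a poor substrate for acyl anion formation. After A4, ketone reduction, desilylation, lactonisation, protection and α-methylenation are still required.
- Comparison: the Stetter road is self-correcting at C7 but costs about five extra steps after ring closure. The chosen plan compensates by delivering the finished lactone directly, at the price of a kinetically determined C6/C7 outcome.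

**Alternative 3:** Keep the ring intact and mask the vinyl and propenyl arms as a bicyclo[2.2.0]hexane. Heating the tricyclic lactone A5 to about 200 °C would cleave C1–C4 and C2–C3 and give the dihydro lactone A6.
- Merits: the cis relation of the two arms is guaranteed by the fused four-membered rings. With the alkenes masked, reagents that the chosen route must avoid could be used earlier.
- Weak points: A5 is harder to make than the target. The product is a cis-1,2-dialkenylcyclohexane that can enter Cope equilibration at the temperature of its formation. Other fragmentation modes of the strained ring compete. The C11 methylene still has to be added.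
- Comparison: alkene masking is a real advantage. The chosen plan answers it by using only reagents that leave isolated alkenes alone and by never heating the divinyl system.

Key step: step 18

Assumption: the (R,R)-antipode of the diazaborolidine is taken to be the one that exposes the ketene acetal face leading to (2R)-14; the antipodal diamine is equally available, so a reversed assignment changes only which antipode is used.

## Route

Step 1
Reactants: 1 (R)-glycidol
Product: 2 (2S)-pent-4-yne-1,2-diol
Conditions: LiC≡CH·H2NCH2CH2NH2 (3 equiv), DMSO, 0 °C → rt; aq. NH4Cl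
Reagents that add atoms: LiC≡CH·H2NCH2CH2NH2 (lithium acetylide–ethylenediamine complex), [Li]C#C.NCCN
Why: Acetylide opens the epoxide by SN2 attack at the unsubstituted carbon; the stereocentre is not touched, and its descriptor changes from R to S only because the substituent priorities change.

Step 2
Reactants: 2 (2S)-pent-4-yne-1,2-diol
Product: 3 (4S)-4,5-bis(triethylsilyloxy)pent-1-yne
Conditions: Et3SiCl, imidazole, DMAP (cat.), CH2Cl2, 0 °C → rt
Reagents that add atoms: chlorotriethylsilane, CC[Si](Cl)(CC)CC
Why: Standard silylation of both hydroxyl groups; the primary and the secondary triethylsilyl ether are told apart later by their different behaviour under Swern conditions.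

Step 3
Reactants: 3 (4S)-4,5-bis(triethylsilyloxy)pent-1-yne
Product: 5 methyl (5S)-5,6-bis(triethylsilyloxy)hex-2-ynoate, via lithium acetylide 4 (not isolated)
Conditions: n-BuLi, THF, −78 °C; then ClCO2Me, −78 → 0 °C
Reagents that add atoms: methyl chloroformate, COC(=O)Cl
Why: Deprotonation of the terminal alkyne and C-acylation of the lithium acetylide by the chloroformate; the silyl ethers are inert at this temperature.

Step 4
Reactants: 5 methyl (5S)-5,6-bis(triethylsilyloxy)hex-2-ynoate
Product: 6 methyl (2Z,5S)-3-methyl-5,6-bis(triethylsilyloxy)hex-2-enoate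
Conditions: Me2CuLi (from MeLi and CuI), THF, −78 °C; MeOH at −78 °C, then aq. NH4Cl
Reagents that add atoms: Me2CuLi (lithium dimethylcuprate), [Li+].C[Cu-]C
Why: Syn carbocupration of the ynoate puts methyl and copper cis, and protonation at −78 °C with retention gives the (Z)-enoate with the C9 chain cis to the ester; the low temperature prevents the vinylcopper–allenoate equilibration that would erode the geometry.

Step 5
Reactants: 6 methyl (2Z,5S)-3-methyl-5,6-bis(triethylsilyloxy)hex-2-enoate
Product: 7 (2Z,5S)-3-methyl-5,6-bis(triethylsilyloxy)hex-2-en-1-ol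
Conditions: i-Bu2AlH, CH2Cl2, −78 → 0 °C
Reagents that add atoms: none
Why: 1,2-Reduction of the enoate by the aluminium hydride gives the allylic alcohol without touching the alkene geometry or the silyl ethers.

Step 6
Reactants: 8 monomethyl itaconate (4-methoxy-2-methylidene-4-oxobutanoic acid)
Product: 9 methyl 3-(hydroxymethyl)but-3-enoate
Conditions: BH3·SMe2, THF, −10 °C → rt; MeOH quench, neutral work-up
Reagents that add atoms: none
Why: Borane reduces a free carboxylic acid much faster than an ester or an electron-poor alkene (as with fumaric half-esters), so only the carboxyl that becomes C15 is reduced; neutral work-up and immediate silylation forestall lactonisation of the γ-hydroxy ester.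

Step 7
Reactants: 9 methyl 3-(hydroxymethyl)but-3-enoate
Product: 10 methyl 3-[(tert-butyldimethylsilyloxy)methyl]but-3-enoate
Conditions: t-BuMe2SiCl, imidazole, CH2Cl2, 0 °C → rt
Reagents that add atoms: tert-butyldimethylsilyl chloride, CC(C)(C)[Si](C)(C)Cl
Why: Standard silylation of the primary allylic alcohol.

Step 8
Reactants: 10 methyl 3-[(tert-butyldimethylsilyloxy)methyl]but-3-enoate
Product: 11 3-[(tert-butyldimethylsilyloxy)methyl]but-3-enoic acid
Conditions: LiOH, THF/H2O, 0 °C; aq. HCl to pH 4 at 0 °C
Reagents that add atoms: LiOH (lithium hydroxide), [Li+].[OH-]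
Why: Saponification at 0 °C is faster than enolisation, so the double bond should stay out of conjugation, and the carboxylate formed no longer enolises.

Step 9
Reactants: 7 (2Z,5S)-3-methyl-5,6-bis(triethylsilyloxy)hex-2-en-1-ol; 11 3-[(tert-butyldimethylsilyloxy)methyl]but-3-enoic acid
Product: 12 (2Z,5S)-3-methyl-5,6-bis(triethylsilyloxy)hex-2-en-1-yl 3-[(tert-butyldimethylsilyloxy)methyl]but-3-enoate
Conditions: EDC·HCl, DMAP (0.1 equiv), CH2Cl2, 0 °C → rt
Reagents that add atoms: none
Why: Steglich esterification under nearly neutral conditions; little DMAP and low temperature limit migration of the β,γ-double bond.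

Step 10
Reactants: 12 (2Z,5S)-3-methyl-5,6-bis(triethylsilyloxy)hex-2-en-1-yl 3-[(tert-butyldimethylsilyloxy)methyl]but-3-enoate
Product: 14 (2R,3R,5S)-2-[3-(tert-butyldimethylsilyloxy)prop-1-en-2-yl]-3-ethenyl-3-methyl-5,6-bis(triethylsilyloxy)hexanoic acid, via boron ketene acetal 13 (not isolated)
Conditions: (R,R)-2-bromo-4,5-diphenyl-1,3-bis{[3,5-bis(trifluoromethyl)phenyl]sulfonyl}-1,3,2-diazaborolidine (from the bis-sulfonamide and BBr3), Et3N, toluene–hexane, −78 °C; then 4 °C; aq. work-up
Reagents that add atoms: none
Why: Enantioselective ester-enolate Claisen rearrangement (Ireland–Claisen type) through a chiral boron ketene acetal: soft enolisation with Et3N in a non-polar medium should give the ketene acetal with the 2-propenyl group cis to the allyloxy oxygen, and the chair of the [3,3] shift with the (Z)-allyl unit then places C4 and C9 axial, which translates into vinyl cis to the C5 arm. The C2-symmetric diazaborolidine shields one face of the ketene acetal and so fixes C5 and, through the chair, C10; the remote C8 centre is a spectator.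

Step 11
Reactants: 14 (2R,3R,5S)-2-[3-(tert-butyldimethylsilyloxy)prop-1-en-2-yl]-3-ethenyl-3-methyl-5,6-bis(triethylsilyloxy)hexanoic acid
Product: 15 (2R,3R,5S)-2-[3-(tert-butyldimethylsilyloxy)prop-1-en-2-yl]-3-ethenyl-3-methyl-5,6-bis(triethylsilyloxy)hexan-1-ol
Conditions: LiAlH4, THF, 0 °C → rt
Reagents that add atoms: none
Why: Hydride reduction of the hindered carboxylic acid to the primary alcohol; isolated alkenes and silyl ethers are inert to the reagent at this temperature.

Step 12
Reactants: 15 (2R,3R,5S)-2-[3-(tert-butyldimethylsilyloxy)prop-1-en-2-yl]-3-ethenyl-3-methyl-5,6-bis(triethylsilyloxy)hexan-1-ol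
Product: 16 4-methoxybenzyl ether of 15 (C6–O-PMB)
Conditions: NaH, 4-methoxybenzyl chloride, n-Bu4NI (cat.), THF/DMF, 0 °C → rt
Reagents that add atoms: 4-methoxybenzyl chloride, COc1ccc(CCl)cc1
Why: Williamson etherification; the 4-methoxybenzyl ether is the one group that can later be removed oxidatively beside an allylic bromide, an enoate and three silyl ethers.

Step 13
Reactants: 16 4-methoxybenzyl ether of 15
Product: 17 (2S,4R,5R)-5-[3-(tert-butyldimethylsilyloxy)prop-1-en-2-yl]-4-ethenyl-6-[(4-methoxyphenyl)methoxy]-4-methyl-2-(triethylsilyloxy)hexanal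
Conditions: (COCl)2, DMSO, CH2Cl2, −78 → −40 °C; then Et3N, −78 °C → rt
Reagents that add atoms: none
Why: Under Swern conditions a primary triethylsilyl ether is cleaved and oxidised in one operation, while the secondary triethylsilyl ether and the primary tert-butyldimethylsilyl ether stay intact (chemoselective oxidative desilylation); the α-silyloxy aldehyde is used without purification.

Step 14
Reactants: 17 (2S,4R,5R)-5-[3-(tert-butyldimethylsilyloxy)prop-1-en-2-yl]-4-ethenyl-6-[(4-methoxyphenyl)methoxy]-4-methyl-2-(triethylsilyloxy)hexanal; 18 methyl acrylate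
Product: 19 methyl (4S,6R,7R)-7-[3-(tert-butyldimethylsilyloxy)prop-1-en-2-yl]-6-ethenyl-3-hydroxy-8-[(4-methoxyphenyl)methoxy]-6-methyl-2-methylidene-4-(triethylsilyloxy)octanoate (both C3 epimers)
Conditions: methyl acrylate (5 equiv), DABCO (1 equiv), MeOH (small volume), rt
Reagents that add atoms: none
Why: Morita–Baylis–Hillman reaction: the amine adds to the acrylate and the resulting enolate attacks the activated α-silyloxy aldehyde; the new carbinol centre (C7) need not be controlled because it is destroyed in step 15.

Step 15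
Reactants: 19 methyl (4S,6R,7R)-7-[3-(tert-butyldimethylsilyloxy)prop-1-en-2-yl]-6-ethenyl-3-hydroxy-8-[(4-methoxyphenyl)methoxy]-6-methyl-2-methylidene-4-(triethylsilyloxy)octanoate
Product: 20 methyl (2Z,4S,6R,7R)-2-(bromomethyl)-7-[3-(tert-butyldimethylsilyloxy)prop-1-en-2-yl]-6-ethenyl-8-[(4-methoxyphenyl)methoxy]-6-methyl-4-(triethylsilyloxy)oct-2-enoate
Conditions: NBS, Me2S (reagent pre-formed at 0 °C), CH2Cl2, 0 °C → rt
Reagents that add atoms: N-bromosuccinimide, O=C1CCC(=O)N1Br
Why: The bromosulfonium reagent activates the allylic alcohol and bromide attacks C13 with allylic transposition (SN2'), giving the thermodynamically preferred trisubstituted enoate with C8 cis to CH2Br; both C7 epimers converge.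

Step 16
Reactants: 20 methyl (2Z,4S,6R,7R)-2-(bromomethyl)-7-[3-(tert-butyldimethylsilyloxy)prop-1-en-2-yl]-6-ethenyl-8-[(4-methoxyphenyl)methoxy]-6-methyl-4-(triethylsilyloxy)oct-2-enoate
Product: 21 methyl (2Z,4S,6R,7R)-2-(bromomethyl)-7-[3-(tert-butyldimethylsilyloxy)prop-1-en-2-yl]-6-ethenyl-8-hydroxy-6-methyl-4-(triethylsilyloxy)oct-2-enoate
Conditions: DDQ, CH2Cl2/pH 7 phosphate buffer, 0 °C
Reagents that add atoms: none
Why: Oxidative cleavage of the 4-methoxybenzyl ether by electron transfer to DDQ under buffered conditions, which leave the allylic bromide, the enoate and the silyl ethers alone.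

Step 17
Reactants: 21 methyl (2Z,4S,6R,7R)-2-(bromomethyl)-7-[3-(tert-butyldimethylsilyloxy)prop-1-en-2-yl]-6-ethenyl-8-hydroxy-6-methyl-4-(triethylsilyloxy)oct-2-enoate
Product: 22 methyl (2Z,4S,6R,7R)-2-(bromomethyl)-7-[3-(tert-butyldimethylsilyloxy)prop-1-en-2-yl]-6-ethenyl-6-methyl-8-oxo-4-(triethylsilyloxy)oct-2-enoate
Conditions: Dess–Martin periodinane, NaHCO3, CH2Cl2, 0 °C → rt
Reagents that add atoms: none
Why: Dess–Martin oxidation is neutral and amine-free, so neither the 2-(bromomethyl)acrylate nor the epimerisable, β,γ-unsaturated C5 centre is endangered; the aldehyde is taken on at once.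

Step 18
Reactants: 22 methyl (2Z,4S,6R,7R)-2-(bromomethyl)-7-[3-(tert-butyldimethylsilyloxy)prop-1-en-2-yl]-6-ethenyl-6-methyl-8-oxo-4-(triethylsilyloxy)oct-2-enoate
Product: 25 (3aS,4S,6R,7R,7aR)-7-[3-(tert-butyldimethylsilyloxy)prop-1-en-2-yl]-6-ethenyl-6-methyl-3-methylidene-4-(triethylsilyloxy)hexahydro-1-benzofuran-2(3H)-one, via allylchromium species 23 (not isolated), via chromium alkoxide 24 (not isolated)
Conditions: CrCl2 (5 equiv), THF (0.01 M), rt; aq. NH4Cl
Reagents that add atoms: none
Why: Two equivalents of divalent chromium reduce the C13–Br bond to the trivalent allylchromium species 23, which adds through its γ-carbon C7 to the C6 aldehyde in a six-membered chromium-bridged (Zimmerman–Traxler) transition state and regenerates the C11=C13 methylene; the closest known reaction type is the intramolecular Nozaki–Hiyama–Kishi allylation of aldehydes by 2-(bromomethyl)acrylates with lactonisation in the flask. The cyclohexane closes 6-exo-trig at the aldehyde carbon, and the chromium alkoxide 24 then closes the lactone 5-exo-trig at the C12 ester with loss of methoxide. C6 is controlled by the chair-like forming ring: with the C5 arm and the C8 silyloxy group equatorial the aldehyde oxygen must also be equatorial, because an axial oxygen would be syn-axial to the C10 vinyl group. C7 is controlled by the closed transition state, which requires O6 and C11 to be synclinal; with O6 equatorial this puts C11 equatorial and H6/H7 trans-diaxial. The selectivity needed is therefore anti (trans) at C6/C7 relative to the existing C5 and C8 centres. The bromide of step 15 first gives the allylchromium isomer with C8 cis to CH2Cr, whose chair pathway would lead to the axial alkoxide; the vinyl group penalises that pathway, and 1,3-metallotropic shift of chromium interconverts the two allyl geometries, so the all-equatorial, trans-decalin-like pathway should be followed under Curtin–Hammett conditions. The C8 silyl ether reinforces the equatorial preference and prevents lactonisation towards O8, and the neutral medium spares the C5 centre.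

Step 19
Reactants: 25 (3aS,4S,6R,7R,7aR)-7-[3-(tert-butyldimethylsilyloxy)prop-1-en-2-yl]-6-ethenyl-6-methyl-3-methylidene-4-(triethylsilyloxy)hexahydro-1-benzofuran-2(3H)-one
Product: 26 (3aR,4S,6R,7R,7aR)-7-[3-(tert-butyldimethylsilyloxy)prop-1-en-2-yl]-6-ethenyl-4-hydroxy-6-methyl-3-methylidenehexahydro-1-benzofuran-2(3H)-one
Conditions: PPTS (cat.), MeOH/CH2Cl2, 0 °C
Reagents that add atoms: none
Why: The secondary triethylsilyl ether is solvolysed by mild acid far faster than the primary tert-butyldimethylsilyl ether (selective desilylation); the acid is too weak to add methanol to the α-methylene lactone.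

Step 20
Reactants: 27 methyl (2S)-3-hydroxy-2-methylpropanoate
Product: 28 methyl (2S)-3-(tert-butyldimethylsilyloxy)-2-methylpropanoate
Conditions: t-BuMe2SiCl, imidazole, CH2Cl2, 0 °C → rt
Reagents that add atoms: tert-butyldimethylsilyl chloride, CC(C)(C)[Si](C)(C)Cl
Why: Standard silylation; the stereocentre is not involved.

Step 21
Reactants: 28 methyl (2S)-3-(tert-butyldimethylsilyloxy)-2-methylpropanoate
Product: 29 (2S)-3-(tert-butyldimethylsilyloxy)-2-methylpropanoic acid
Conditions: LiOH, THF/MeOH/H2O, 0 °C → rt; aq. HCl to pH 4 at 0 °C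
Reagents that add atoms: LiOH (lithium hydroxide), [Li+].[OH-]
Why: Mild saponification; the α-centre should not epimerise at the carboxylate stage.

Step 22
Reactants: 26 (3aR,4S,6R,7R,7aR)-7-[3-(tert-butyldimethylsilyloxy)prop-1-en-2-yl]-6-ethenyl-4-hydroxy-6-methyl-3-methylidenehexahydro-1-benzofuran-2(3H)-one; 29 (2S)-3-(tert-butyldimethylsilyloxy)-2-methylpropanoic acid
Product: 30 (3aR,4S,6R,7R,7aR)-7-[3-(tert-butyldimethylsilyloxy)prop-1-en-2-yl]-6-ethenyl-6-methyl-3-methylidene-2-oxooctahydro-1-benzofuran-4-yl (2S)-3-(tert-butyldimethylsilyloxy)-2-methylpropanoate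
Conditions: EDC·HCl, DMAP (0.2 equiv), CH2Cl2, 0 °C → rt
Reagents that add atoms: none
Why: Steglich esterification of the only free hydroxyl group; low temperature and little DMAP limit ketene formation and β-elimination of the activated β-silyloxy acid, so the (2S) centre should be retained.

Step 23
Reactants: 30 (3aR,4S,6R,7R,7aR)-7-[3-(tert-butyldimethylsilyloxy)prop-1-en-2-yl]-6-ethenyl-6-methyl-3-methylidene-2-oxooctahydro-1-benzofuran-4-yl (2S)-3-(tert-butyldimethylsilyloxy)-2-methylpropanoate
Product: 31 (3aR,4S,6R,7R,7aR)-6-ethenyl-7-(3-hydroxyprop-1-en-2-yl)-6-methyl-3-methylidene-2-oxooctahydro-1-benzofuran-4-yl (2S)-3-hydroxy-2-methylpropanoate (CNP0133858.2)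
Conditions: HF·pyridine, pyridine, THF, 0 °C → rt
Reagents that add atoms: none
Why: Buffered HF·pyridine removes both primary tert-butyldimethylsilyl ethers without base, so the β-hydroxy ester, the allylic alcohol and the α-methylene lactone are not exposed to conditions that cause elimination, acyl migration or conjugate addition.

## Compound list

1 | (R)-glycidol [(2R)-oxiran-2-ylmethanol] | OC[C@@H]1CO1 | starting material
2 | (2S)-pent-4-yne-1,2-diol | C#CC[C@H](O)CO | intermediate
3 | (4S)-4,5-bis(triethylsilyloxy)pent-1-yne | C#CC[C@H](O[Si](CC)(CC)CC)CO[Si](CC)(CC)CC | intermediate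
4 | lithium acetylide of 3 | [Li]C#CC[C@H](O[Si](CC)(CC)CC)CO[Si](CC)(CC)CC | intermediate (not isolated)
5 | methyl (5S)-5,6-bis(triethylsilyloxy)hex-2-ynoate | COC(=O)C#CC[C@H](O[Si](CC)(CC)CC)CO[Si](CC)(CC)CC | intermediate
6 | methyl (2Z,5S)-3-methyl-5,6-bis(triethylsilyloxy)hex-2-enoate | COC(=O)/C=C(/C)C[C@H](O[Si](CC)(CC)CC)CO[Si](CC)(CC)CC | intermediate
7 | (2Z,5S)-3-methyl-5,6-bis(triethylsilyloxy)hex-2-en-1-ol | OC/C=C(/C)C[C@H](O[Si](CC)(CC)CC)CO[Si](CC)(CC)CC | intermediate
8 | monomethyl itaconate (4-methoxy-2-methylidene-4-oxobutanoic acid) | C=C(CC(=O)OC)C(=O)O | starting material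
9 | methyl 3-(hydroxymethyl)but-3-enoate | C=C(CO)CC(=O)OC | intermediate
10 | methyl 3-[(tert-butyldimethylsilyloxy)methyl]but-3-enoate | C=C(CO[Si](C)(C)C(C)(C)C)CC(=O)OC | intermediate
11 | 3-[(tert-butyldimethylsilyloxy)methyl]but-3-enoic acid | C=C(CO[Si](C)(C)C(C)(C)C)CC(=O)O | intermediate
12 | (2Z,5S)-3-methyl-5,6-bis(triethylsilyloxy)hex-2-en-1-yl 3-[(tert-butyldimethylsilyloxy)methyl]but-3-enoate | C=C(CO[Si](C)(C)C(C)(C)C)CC(=O)OC/C=C(/C)C[C@H](O[Si](CC)(CC)CC)CO[Si](CC)(CC)CC | intermediate
13 | boron ketene acetal of 12 (O-bound (R,R)-diazaborolidinyl group; 2-propenyl group cis to the allyloxy oxygen) | C=C(CO[Si](C)(C)C(C)(C)C)/C=C(/OB1N(S(=O)(=O)c2cc(cc(c2)C(F)(F)F)C(F)(F)F)[C@H](c2ccccc2)[C@@H](c2ccccc2)N1S(=O)(=O)c1cc(cc(c1)C(F)(F)F)C(F)(F)F)OC/C=C(/C)C[C@H](O[Si](CC)(CC)CC)CO[Si](CC)(CC)CC | intermediate (not isolated)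
14 | (2R,3R,5S)-2-[3-(tert-butyldimethylsilyloxy)prop-1-en-2-yl]-3-ethenyl-3-methyl-5,6-bis(triethylsilyloxy)hexanoic acid | C=C[C@@](C)(C[C@H](O[Si](CC)(CC)CC)CO[Si](CC)(CC)CC)[C@@H](C(=O)O)C(=C)CO[Si](C)(C)C(C)(C)C | intermediate
15 | (2R,3R,5S)-2-[3-(tert-butyldimethylsilyloxy)prop-1-en-2-yl]-3-ethenyl-3-methyl-5,6-bis(triethylsilyloxy)hexan-1-ol | C=C[C@@](C)(C[C@H](O[Si](CC)(CC)CC)CO[Si](CC)(CC)CC)[C@@H](CO)C(=C)CO[Si](C)(C)C(C)(C)C | intermediate
16 | 4-methoxybenzyl ether of 15 | C=C[C@@](C)(C[C@H](O[Si](CC)(CC)CC)CO[Si](CC)(CC)CC)[C@@H](COCc1ccc(OC)cc1)C(=C)CO[Si](C)(C)C(C)(C)C | intermediate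
17 | (2S,4R,5R)-5-[3-(tert-butyldimethylsilyloxy)prop-1-en-2-yl]-4-ethenyl-6-[(4-methoxyphenyl)methoxy]-4-methyl-2-(triethylsilyloxy)hexanal | C=C[C@@](C)(C[C@H](O[Si](CC)(CC)CC)C=O)[C@@H](COCc1ccc(OC)cc1)C(=C)CO[Si](C)(C)C(C)(C)C | intermediate
18 | methyl acrylate | C=CC(=O)OC | starting material
19 | methyl (4S,6R,7R)-7-[3-(tert-butyldimethylsilyloxy)prop-1-en-2-yl]-6-ethenyl-3-hydroxy-8-[(4-methoxyphenyl)methoxy]-6-methyl-2-methylidene-4-(triethylsilyloxy)octanoate (both C3 epimers) | C=C[C@@](C)(C[C@H](O[Si](CC)(CC)CC)C(O)C(=C)C(=O)OC)[C@@H](COCc1ccc(OC)cc1)C(=C)CO[Si](C)(C)C(C)(C)C | intermediate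
20 | methyl (2Z,4S,6R,7R)-2-(bromomethyl)-7-[3-(tert-butyldimethylsilyloxy)prop-1-en-2-yl]-6-ethenyl-8-[(4-methoxyphenyl)methoxy]-6-methyl-4-(triethylsilyloxy)oct-2-enoate | C=C[C@@](C)(C[C@H](O[Si](CC)(CC)CC)/C=C(/C(=O)OC)CBr)[C@@H](COCc1ccc(OC)cc1)C(=C)CO[Si](C)(C)C(C)(C)C | intermediate
21 | methyl (2Z,4S,6R,7R)-2-(bromomethyl)-7-[3-(tert-butyldimethylsilyloxy)prop-1-en-2-yl]-6-ethenyl-8-hydroxy-6-methyl-4-(triethylsilyloxy)oct-2-enoate | C=C[C@@](C)(C[C@H](O[Si](CC)(CC)CC)/C=C(/C(=O)OC)CBr)[C@@H](CO)C(=C)CO[Si](C)(C)C(C)(C)C | intermediate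
22 | methyl (2Z,4S,6R,7R)-2-(bromomethyl)-7-[3-(tert-butyldimethylsilyloxy)prop-1-en-2-yl]-6-ethenyl-6-methyl-8-oxo-4-(triethylsilyloxy)oct-2-enoate | C=C[C@@](C)(C[C@H](O[Si](CC)(CC)CC)/C=C(/C(=O)OC)CBr)[C@@H](C=O)C(=C)CO[Si](C)(C)C(C)(C)C | intermediate
23 | allylchromium species from 22 (CH2–CrCl2 at C13, trivalent chromium; alkene geometry fluxional) | C=C[C@@](C)(C[C@H](O[Si](CC)(CC)CC)C=C(C(=O)OC)C[Cr](Cl)Cl)[C@@H](C=O)C(=C)CO[Si](C)(C)C(C)(C)C | intermediate (not isolated)
24 | chromium alkoxide of the cyclised hydroxy ester (O6–CrCl2, trivalent chromium; ring substituents as in 25) | C=C[C@@]1(C)C[C@H](O[Si](CC)(CC)CC)[C@@H](C(=C)C(=O)OC)[C@H](O[Cr](Cl)Cl)[C@H]1C(=C)CO[Si](C)(C)C(C)(C)C | intermediate (not isolated)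
25 | (3aS,4S,6R,7R,7aR)-7-[3-(tert-butyldimethylsilyloxy)prop-1-en-2-yl]-6-ethenyl-6-methyl-3-methylidene-4-(triethylsilyloxy)hexahydro-1-benzofuran-2(3H)-one | C=C[C@@]1(C)C[C@H](O[Si](CC)(CC)CC)[C@H]2C(=C)C(=O)O[C@@H]2[C@H]1C(=C)CO[Si](C)(C)C(C)(C)C | intermediate
26 | (3aR,4S,6R,7R,7aR)-7-[3-(tert-butyldimethylsilyloxy)prop-1-en-2-yl]-6-ethenyl-4-hydroxy-6-methyl-3-methylidenehexahydro-1-benzofuran-2(3H)-one | C=C[C@@]1(C)C[C@H](O)[C@H]2C(=C)C(=O)O[C@@H]2[C@H]1C(=C)CO[Si](C)(C)C(C)(C)C | intermediate
27 | methyl (2S)-3-hydroxy-2-methylpropanoate | COC(=O)[C@@H](C)CO | starting material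
28 | methyl (2S)-3-(tert-butyldimethylsilyloxy)-2-methylpropanoate | COC(=O)[C@@H](C)CO[Si](C)(C)C(C)(C)C | intermediate
29 | (2S)-3-(tert-butyldimethylsilyloxy)-2-methylpropanoic acid | OC(=O)[C@@H](C)CO[Si](C)(C)C(C)(C)C | intermediate
30 | (3aR,4S,6R,7R,7aR)-7-[3-(tert-butyldimethylsilyloxy)prop-1-en-2-yl]-6-ethenyl-6-methyl-3-methylidene-2-oxooctahydro-1-benzofuran-4-yl (2S)-3-(tert-butyldimethylsilyloxy)-2-methylpropanoate | C=C[C@@]1(C)C[C@H](OC(=O)[C@@H](C)CO[Si](C)(C)C(C)(C)C)[C@H]2C(=C)C(=O)O[C@@H]2[C@H]1C(=C)CO[Si](C)(C)C(C)(C)C | intermediate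
31 | (3aR,4S,6R,7R,7aR)-6-ethenyl-7-(3-hydroxyprop-1-en-2-yl)-6-methyl-3-methylidene-2-oxooctahydro-1-benzofuran-4-yl (2S)-3-hydroxy-2-methylpropanoate | C=C[C@@]1(C)C[C@H](OC(=O)[C@@H](C)CO)[C@H]2C(=C)C(=O)O[C@@H]2[C@H]1C(=C)CO | target

## Step count and weak points

Total: 23 steps. Longest linear sequence: 18 steps (steps 1–5, 9–19, 22, 23, from glycidol 1).

**Step 18 (key step).** The most likely failure is ring closure through the competing chair in which the allylchromium keeps the geometry it is born with (C8 cis to CH2Cr). That would give the cis-fused lactone with an axial O6, because 2-(alkoxycarbonyl)allylchromium species tend to prefer this geometry. Protonation of the allylchromium before cyclisation is a lesser risk.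
Fallback, from 17 back to 25, closing the same C6–C7 bond and the same lactone by a ketyl radical instead of an allylmetal:
- Horner–Wadsworth–Emmons reaction of 17 with trimethyl phosphonoacetate (LiCl, DBU, MeCN) should give the (E)-enoate F1.
- DDQ should give the C6 alcohol F2, and Dess–Martin oxidation the aldehyde F3.
- SmI2 (divalent samarium) in THF/MeOH at −78 °C should generate the C6 ketyl, which adds 6-exo to C7 of the (E)-enoate with the usual anti preference and lactonises to the saturated lactone F4 (the same structure as A6).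
- LDA and Eschenmoser's salt should give the Mannich base F5; MeI and then NaHCO3 should eliminate it to 25.

**Step 10.** The ketene acetal may form with the other geometry (2-propenyl cis to the O–B oxygen), which would deliver the C5 epimer. Facial control by the boron reagent may be incomplete at these congested termini, and the Lewis-acidic boron may cleave a silyl ether during the long reaction time.
Fallback, from 3 back to 14, using the allylic partner of opposite geometry:
- Carboalumination of 3 (Me3Al, Cp2ZrCl2 (zirconocene dichloride), CH2Cl2; then n-BuLi and paraformaldehyde) should give the (E)-allylic alcohol F6 in one step.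
- Esterification with 11 gives the (E)-ester F7.
- Rearrangement of F7 through the ketene acetal of the other geometry (the (S,S)-boron reagent, i-Pr2NEt, CH2Cl2) leads through the same chair analysis to 14.

**Step 14.** The amine-catalysed addition may be very slow with this hindered aldehyde, and prolonged exposure to base invites epimerisation at C8 or loss of the α-silyloxy group.
Fallback, from 17 to 19 without amine catalysis: hydroalumination of methyl propiolate with i-Bu2AlH and N-methylmorpholine N-oxide in THF gives the α-(methoxycarbonyl)vinylaluminium reagent, which adds to 17 at −78 → 0 °C and should give 19 directly. No new compound arises (F0).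

**Step 13.** Discrimination between the two triethylsilyl ethers may be incomplete (loss of the secondary ether or incomplete conversion of the primary one), because the selectivity rests only on rate.
Fallback, from 16 to 17 in two steps: HF·pyridine/pyridine in THF at 0 °C should remove only the primary triethylsilyl ether and give the C7 alcohol F8, and Dess–Martin oxidation then gives 17.

**Step 19.** The primary allylic tert-butyldimethylsilyl ether at C15 may be lost together with the triethylsilyl ether, because the margin between the two is kinetic.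
Fallback, from 25 to 26 by reversing the order: HF·pyridine should remove both silyl groups and give the diol F9, and t-BuMe2SiCl/imidazole at −20 °C should then silylate the unhindered primary allylic hydroxyl in preference to the ring-bound secondary one, giving 26.

## Further compounds

F1 | step 18 | methyl (2E,4S,6R,7R)-7-[3-(tert-butyldimethylsilyloxy)prop-1-en-2-yl]-6-ethenyl-8-[(4-methoxyphenyl)methoxy]-6-methyl-4-(triethylsilyloxy)oct-2-enoate | C=C[C@@](C)(C[C@H](O[Si](CC)(CC)CC)/C=C/C(=O)OC)[C@@H](COCc1ccc(OC)cc1)C(=C)CO[Si](C)(C)C(C)(C)C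
F2 | step 18 | methyl (2E,4S,6R,7R)-7-[3-(tert-butyldimethylsilyloxy)prop-1-en-2-yl]-6-ethenyl-8-hydroxy-6-methyl-4-(triethylsilyloxy)oct-2-enoate | C=C[C@@](C)(C[C@H](O[Si](CC)(CC)CC)/C=C/C(=O)OC)[C@@H](CO)C(=C)CO[Si](C)(C)C(C)(C)C
F3 | step 18 | methyl (2E,4S,6R,7R)-7-[3-(tert-butyldimethylsilyloxy)prop-1-en-2-yl]-6-ethenyl-6-methyl-8-oxo-4-(triethylsilyloxy)oct-2-enoate | C=C[C@@](C)(C[C@H](O[Si](CC)(CC)CC)/C=C/C(=O)OC)[C@@H](C=O)C(=C)CO[Si](C)(C)C(C)(C)C
F4 | step 18 | (3aS,4S,6R,7R,7aR)-7-[3-(tert-butyldimethylsilyloxy)prop-1-en-2-yl]-6-ethenyl-6-methyl-4-(triethylsilyloxy)hexahydro-1-benzofuran-2(3H)-one | C=C[C@@]1(C)C[C@H](O[Si](CC)(CC)CC)[C@H]2CC(=O)O[C@@H]2[C@H]1C(=C)CO[Si](C)(C)C(C)(C)C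
F5 | step 18 | 3-[(dimethylamino)methyl] derivative of F4 (C3 epimers) | C=C[C@@]1(C)C[C@H](O[Si](CC)(CC)CC)[C@H]2C(CN(C)C)C(=O)O[C@@H]2[C@H]1C(=C)CO[Si](C)(C)C(C)(C)C
F6 | step 10 | (2E,5S)-3-methyl-5,6-bis(triethylsilyloxy)hex-2-en-1-ol | OC/C=C(\C)C[C@H](O[Si](CC)(CC)CC)CO[Si](CC)(CC)CC
F7 | step 10 | (2E,5S)-3-methyl-5,6-bis(triethylsilyloxy)hex-2-en-1-yl 3-[(tert-butyldimethylsilyloxy)methyl]but-3-enoate | C=C(CO[Si](C)(C)C(C)(C)C)CC(=O)OC/C=C(\C)C[C@H](O[Si](CC)(CC)CC)CO[Si](CC)(CC)CC
F0 | step 14 | none | none
F8 | step 13 | (2S,4R,5R)-5-[3-(tert-butyldimethylsilyloxy)prop-1-en-2-yl]-4-ethenyl-6-[(4-methoxyphenyl)methoxy]-4-methyl-2-(triethylsilyloxy)hexan-1-ol | C=C[C@@](C)(C[C@H](O[Si](CC)(CC)CC)CO)[C@@H](COCc1ccc(OC)cc1)C(=C)CO[Si](C)(C)C(C)(C)C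
F9 | step 19 | (3aR,4S,6R,7R,7aR)-6-ethenyl-4-hydroxy-7-(3-hydroxyprop-1-en-2-yl)-6-methyl-3-methylidenehexahydro-1-benzofuran-2(3H)-one | C=C[C@@]1(C)C[C@H](O)[C@H]2C(=C)C(=O)O[C@@H]2[C@H]1C(=C)CO
A1 | alternative 1 | 4-(tert-butyldimethylsilyloxy)-2-methylidenehexa-3,5-dien-1-yl 2-methylprop-2-enoate | C=C(C)C(=O)OCC(=C)C=C(O[Si](C)(C)C(C)(C)C)C=C
A2 | alternative 1 | cis-fused 8a-methyl-4-methylidene-5-(tert-butyldimethylsilyloxy)-3,4,4a,7,8,8a-hexahydroisochromen-1-one (C5 and C10 as in the target) | O=C3[C@@]1(C)CCC=C(O[Si](C)(C)C(C)(C)C)[C@H]1C(=C)CO3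
A3 | alternative 2 | tert-butyl (E)-enoate with C8 aldehyde, C6 triethylsilyl ether and C15 tert-butyldimethylsilyl ether (C5, C6, C10 as in the target) | C=C[C@@](C)(CC=O)[C@@H]([C@@H](O[Si](CC)(CC)CC)/C=C/C(=O)OC(C)(C)C)C(=C)CO[Si](C)(C)C(C)(C)C
A4 | alternative 2 | C8 cyclohexanone with the C7 tert-butyl acetate side chain | C=C[C@@]1(C)CC(=O)[C@@H](CC(=O)OC(C)(C)C)[C@H](O[Si](CC)(CC)CC)[C@H]1C(=C)CO[Si](C)(C)C(C)(C)C
A5 | alternative 3 | tricyclic lactone with C1–C4 and C2–C3 closed as a bicyclo[2.2.0]hexane (outer four-membered ring anti to the cyclohexane) | C3[C@@H]4[C@@]1(C)C[C@H](O[Si](CC)(CC)CC)[C@H]2CC(=O)O[C@@H]2[C@H]1[C@]4(CO[Si](C)(C)C(C)(C)C)C3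
A6 | alternative 3 | 11,13-dihydro lactone core (C8 triethylsilyl ether, C15 tert-butyldimethylsilyl ether) | C=C[C@@]1(C)C[C@H](O[Si](CC)(CC)CC)[C@H]2CC(=O)O[C@@H]2[C@H]1C(=C)CO[Si](C)(C)C(C)(C)C
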